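**Plan**

1. Cuts: first the six O–benzyl bonds of a hexabenzyl ether; then the bond between C-3 of the flavanone and C-3 of chalcone ring B, which gives the silyl enol ether of (2R)-tri-O-benzylnaringenin (carbon nucleophile) and an aryl(2,4,6-trimethoxyphenyl)iodonium salt of tri-O-benzylisoliquiritigenin (aryl cation equivalent); last the C-2–aryl bond of the flavanone (1,4-addition to a chromone) and the Cα=Cβ bond of the chalcone (aldol condensation).
2. Enabling feature: both carbons of the central bond are natively nucleophilic. C-3 is the α-carbon of the C-4 ketone of ring C and its only enolisable site (C-4a is aromatic); the ring-B carbon is ortho to the phenolic oxygen. Their union is therefore an oxidative coupling, as in the biosynthesis. Here the two-electron oxidation is stored in the aryl partner as iodine(III), at the ortho position that is bought as the iodide, and the enol is fixed as its silyl ether, so no base or free enolate meets the base-labile ring C.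
3. Forward order: ring C is closed first as a chromone, the C-2 aryl group is added and the enol silane is formed; in parallel the chalcone is condensed and its iodide raised to the iodonium salt; one copper-catalysed step joins the two complete C15 halves; global debenzylation ends the route.
4. Stereochemistry: C-2 (R) comes from catalyst control in the rhodium-catalysed 1,4-addition; C-3 (S) comes from substrate control in the key step (the aryl group enters anti to the C-2 aryl group, and 2,3-trans is also the thermodynamic isomer); the E alkene comes from E1cB dehydration in the Claisen–Schmidt step.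

Key step: step 7

Remark: the (R)-configured bisphosphine is assumed to deliver the aryl group to the face of the chromone that gives the 2R flavanone; if the sense of induction is the opposite, the antipodal ligand is used. The four numbered starting materials are taken as commercially available.

**Route**

Step 1
Reactants: 1 1-[2,4-bis(benzyloxy)-6-hydroxyphenyl]ethan-1-one
Product: 3 5,7-bis(benzyloxy)-4H-chromen-4-one, via enaminone 2 (not isolated)
Conditions: Me2NCH(OMe)2, toluene, 100 °C; then conc. HCl, CH2Cl2, 40 °C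
Reagents that add atoms: N,N-dimethylformamide dimethyl acetal, COC(OC)N(C)C
Why: Condensation of the methyl ketone with the amide acetal should give the β-dimethylaminoenone 2, and acid then triggers conjugate addition of the 6-hydroxyl group with loss of dimethylamine (6-endo addition–elimination, the enaminone route to chromones); the benzyl ethers tolerate both stages.

Step 2
Reactants: 3 5,7-bis(benzyloxy)-4H-chromen-4-one; 4 [4-(benzyloxy)phenyl]boronic acid
Product: 5 (2R)-5,7-bis(benzyloxy)-2-[4-(benzyloxy)phenyl]-2,3-dihydro-4H-chromen-4-one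
Conditions: [Rh(OH)(cod)]2 (cat.), (R)-MeO-F12-BIPHEP [(6,6'-dimethoxybiphenyl-2,2'-diyl)bis[bis(3,4,5-trifluorophenyl)phosphine]] (cat.), CH2Cl2/H2O, rt
Reagents that add atoms: none
Why: Hayashi–Miyaura rhodium-catalysed asymmetric 1,4-addition of an arylboronic acid to a chromone, in which the aryl–Rh(I) species adds across C-2=C-3 on the enantioface selected by the electron-poor chiral bisphosphine (sets C-2 as R) and fast protonolysis of the rhodium oxa-π-allyl by water should outrun retro-oxa-Michael opening of ring C.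

Step 3
Reactants: 5 (2R)-5,7-bis(benzyloxy)-2-[4-(benzyloxy)phenyl]-2,3-dihydro-4H-chromen-4-one
Product: 6 tert-butyl{[(2R)-5,7-bis(benzyloxy)-2-[4-(benzyloxy)phenyl]-2H-chromen-4-yl]oxy}dimethylsilane
Conditions: TBSOTf, Et3N, CH2Cl2, 0 °C
Reagents that add atoms: tert-butyldimethylsilyl trifluoromethanesulfonate, CC(C)(C)[Si](C)(C)OS(=O)(=O)C(F)(F)F
Why: Soft enolisation (silyl triflate and tertiary amine) in which the O-silylated ketone can lose a proton only from C-3, no metal enolate is formed so ring C should not open, and C-2 is not touched.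

Step 4
Reactants: 7 4-hydroxy-3-iodobenzaldehyde
Product: 8 4-(benzyloxy)-3-iodobenzaldehyde
Conditions: BnBr, K2CO3, DMF, rt
Reagents that add atoms: benzyl bromide, BrCc1ccccc1
Why: Williamson ether synthesis on the acidic phenol para to the formyl group; aldehyde and aryl iodide are inert to carbonate.

Step 5
Reactants: 8 4-(benzyloxy)-3-iodobenzaldehyde; 9 1-[2,4-bis(benzyloxy)phenyl]ethan-1-one
Product: 10 (2E)-1-[2,4-bis(benzyloxy)phenyl]-3-[4-(benzyloxy)-3-iodophenyl]prop-2-en-1-one
Conditions: KOH, EtOH/THF, rt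
Reagents that add atoms: none
Why: Claisen–Schmidt condensation of a non-enolisable aldehyde with a methyl ketone, whose E1cB dehydration should give the conjugated E enone; benzyl ethers and the aryl iodide are stable to hydroxide.

Step 6
Reactants: 10 (2E)-1-[2,4-bis(benzyloxy)phenyl]-3-[4-(benzyloxy)-3-iodophenyl]prop-2-en-1-one
Product: 13 {2-(benzyloxy)-5-[(1E)-3-[2,4-bis(benzyloxy)phenyl]-3-oxoprop-1-en-1-yl]phenyl}(2,4,6-trimethoxyphenyl)iodonium trifluoromethanesulfonate, via iodane 11 (not isolated), via iodonium tosylate 12 (not isolated)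
Conditions: mCPBA, TsOH·H2O, MeCN/CH2Cl2, rt; then 1,3,5-trimethoxybenzene, rt; then aq. NaOTf, CH2Cl2
Reagents that add atoms: 1,3,5-trimethoxybenzene, COc1cc(OC)cc(OC)c1; sodium trifluoromethanesulfonate, [Na+].[O-]S(=O)(=O)C(F)(F)F; for the intermediates 11 and 12 only: 3-chloroperbenzoic acid, O=C(OO)c1cccc(Cl)c1; 4-methylbenzenesulfonic acid, Cc1ccc(S(=O)(=O)O)cc1
Why: One-pot unsymmetrical diaryliodonium synthesis, in which peracid and sulfonic acid oxidise the electron-rich aryl iodide to the [hydroxy(tosyloxy)iodo]arene 11, trimethoxybenzene is substituted at iodine(III) to give 12 and anion metathesis installs the weakly coordinating triflate needed for copper catalysis; the enone and the acyl-deactivated dialkoxyarene should react more slowly than the iodide and trimethoxybenzene.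

Step 7
Reactants: 6 tert-butyl{[(2R)-5,7-bis(benzyloxy)-2-[4-(benzyloxy)phenyl]-2H-chromen-4-yl]oxy}dimethylsilane; 13 {2-(benzyloxy)-5-[(1E)-3-[2,4-bis(benzyloxy)phenyl]-3-oxoprop-1-en-1-yl]phenyl}(2,4,6-trimethoxyphenyl)iodonium trifluoromethanesulfonate
Product: 14 (2R,3S)-5,7-bis(benzyloxy)-2-[4-(benzyloxy)phenyl]-3-{2-(benzyloxy)-5-[(1E)-3-[2,4-bis(benzyloxy)phenyl]-3-oxoprop-1-en-1-yl]phenyl}-2,3-dihydro-4H-chromen-4-one
Conditions: Cu(OTf)2 (10 mol %), 2,6-di-tert-butylpyridine, CH2Cl2, 0 °C to rt
Reagents that add atoms: none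
Why: Cu(OTf)2 is reduced in situ to Cu(I), which adds oxidatively to iodonium salt 13 with loss of 2-iodo-1,3,5-trimethoxybenzene to give an electrophilic aryl–Cu(III) triflate; the π-nucleophilic C-3 of enol silane 6 attacks this centre, and reductive elimination with loss of TBSOTf should form the bond between C-3 of ring C and C-3 of ring B and return Cu(I). The closest known reaction type is the copper-catalysed (and the fluoride-mediated metal-free) α-arylation of silyl enol ethers and silyl ketene acetals with diaryliodonium salts. No ring is closed; the step joins the two intact C15 halves and completes the carbon skeleton. The new stereocentre C-3 is controlled by the C-2 aryl group, which shields one face of the 2H-chromene so that the aryl group enters anti (2,3-trans, 3S); the same diequatorial isomer is favoured thermodynamically should C-3 enolise. Three selectivities are needed: transfer of the chalcone aryl group and not the auxiliary ring, secured by the two ortho-methoxy groups and the electron richness of the trimethoxyphenyl ligand; arylation at carbon in preference to Mukaiyama–Michael addition of 6 to the enone, secured by the fast, soft aryl–Cu(III) electrophile at low temperature with the hindered pyridine buffering adventitious triflic acid; and retention at C-2, secured by the absence of base and of any free enolate, so that ring C cannot open by retro-oxa-Michael reaction.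

Step 8
Reactants: 14 (2R,3S)-5,7-bis(benzyloxy)-2-[4-(benzyloxy)phenyl]-3-{2-(benzyloxy)-5-[(1E)-3-[2,4-bis(benzyloxy)phenyl]-3-oxoprop-1-en-1-yl]phenyl}-2,3-dihydro-4H-chromen-4-one
Product: 15 (2R,3S)-3-{5-[(1E)-3-(2,4-dihydroxyphenyl)-3-oxoprop-1-en-1-yl]-2-hydroxyphenyl}-5,7-dihydroxy-2-(4-hydroxyphenyl)-2,3-dihydro-4H-chromen-4-one
Conditions: BCl3, pentamethylbenzene, CH2Cl2, −78 °C; then MeOH, −78 °C, aq. NaHCO3
Reagents that add atoms: none
Why: Lewis-acid debenzylation of aryl benzyl ethers at −78 °C with pentamethylbenzene as a non-Lewis-basic benzyl-cation scavenger (Friedel–Crafts trapping), which should leave the enone unreduced and the C-2–O bond and both stereocentres intact, and avoids the hot protic acid that could cyclodehydrate the 2-hydroxyaryl ketone to a benzofuran.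

**Compound list**

1 | 1-[2,4-bis(benzyloxy)-6-hydroxyphenyl]ethan-1-one | CC(=O)c1c(O)cc(OCc2ccccc2)cc1OCc1ccccc1 | starting material
2 | (2E)-1-[2,4-bis(benzyloxy)-6-hydroxyphenyl]-3-(dimethylamino)prop-2-en-1-one | CN(C)/C=C/C(=O)c1c(O)cc(OCc2ccccc2)cc1OCc1ccccc1 | intermediate
3 | 5,7-bis(benzyloxy)-4H-chromen-4-one | O=c1ccoc2cc(OCc3ccccc3)cc(OCc3ccccc3)c12 | intermediate
4 | [4-(benzyloxy)phenyl]boronic acid | OB(O)c1ccc(OCc2ccccc2)cc1 | starting material
5 | (2R)-5,7-bis(benzyloxy)-2-[4-(benzyloxy)phenyl]-2,3-dihydro-4H-chromen-4-one | O=C1C[C@H](c2ccc(OCc3ccccc3)cc2)Oc2cc(OCc3ccccc3)cc(OCc3ccccc3)c12 | intermediate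
6 | tert-butyl{[(2R)-5,7-bis(benzyloxy)-2-[4-(benzyloxy)phenyl]-2H-chromen-4-yl]oxy}dimethylsilane | CC(C)(C)[Si](C)(C)OC1=C[C@H](c2ccc(OCc3ccccc3)cc2)Oc2cc(OCc3ccccc3)cc(OCc3ccccc3)c12 | intermediate
7 | 4-hydroxy-3-iodobenzaldehyde | O=Cc1ccc(O)c(I)c1 | starting material
8 | 4-(benzyloxy)-3-iodobenzaldehyde | O=Cc1ccc(OCc2ccccc2)c(I)c1 | intermediate
9 | 1-[2,4-bis(benzyloxy)phenyl]ethan-1-one | CC(=O)c1ccc(OCc2ccccc2)cc1OCc1ccccc1 | starting material
10 | (2E)-1-[2,4-bis(benzyloxy)phenyl]-3-[4-(benzyloxy)-3-iodophenyl]prop-2-en-1-one | O=C(/C=C/c1ccc(OCc2ccccc2)c(I)c1)c1ccc(OCc2ccccc2)cc1OCc1ccccc1 | intermediate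
11 | {2-(benzyloxy)-5-[(1E)-3-[2,4-bis(benzyloxy)phenyl]-3-oxoprop-1-en-1-yl]phenyl}(hydroxy)(tosyloxy)-λ3-iodane | O=C(/C=C/c1ccc(OCc2ccccc2)c(I(O)OS(=O)(=O)c2ccc(C)cc2)c1)c1ccc(OCc2ccccc2)cc1OCc1ccccc1 | intermediate
12 | {2-(benzyloxy)-5-[(1E)-3-[2,4-bis(benzyloxy)phenyl]-3-oxoprop-1-en-1-yl]phenyl}(2,4,6-trimethoxyphenyl)iodonium 4-methylbenzenesulfonate | COc1cc(OC)c([I+]c2cc(/C=C/C(=O)c3ccc(OCc4ccccc4)cc3OCc3ccccc3)ccc2OCc2ccccc2)c(OC)c1.Cc1ccc(S(=O)(=O)[O-])cc1 | intermediate
13 | {2-(benzyloxy)-5-[(1E)-3-[2,4-bis(benzyloxy)phenyl]-3-oxoprop-1-en-1-yl]phenyl}(2,4,6-trimethoxyphenyl)iodonium trifluoromethanesulfonate | COc1cc(OC)c([I+]c2cc(/C=C/C(=O)c3ccc(OCc4ccccc4)cc3OCc3ccccc3)ccc2OCc2ccccc2)c(OC)c1.[O-]S(=O)(=O)C(F)(F)F | intermediate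
14 | (2R,3S)-5,7-bis(benzyloxy)-2-[4-(benzyloxy)phenyl]-3-{2-(benzyloxy)-5-[(1E)-3-[2,4-bis(benzyloxy)phenyl]-3-oxoprop-1-en-1-yl]phenyl}-2,3-dihydro-4H-chromen-4-one | O=C(/C=C/c1ccc(OCc2ccccc2)c([C@@H]3C(=O)c4c(OCc5ccccc5)cc(OCc5ccccc5)cc4O[C@H]3c3ccc(OCc4ccccc4)cc3)c1)c1ccc(OCc2ccccc2)cc1OCc1ccccc1 | intermediate
15 | (2R,3S)-3-{5-[(1E)-3-(2,4-dihydroxyphenyl)-3-oxoprop-1-en-1-yl]-2-hydroxyphenyl}-5,7-dihydroxy-2-(4-hydroxyphenyl)-2,3-dihydro-4H-chromen-4-one | O=C(/C=C/c1ccc(O)c([C@@H]2C(=O)c3c(O)cc(O)cc3O[C@H]2c2ccc(O)cc2)c1)c1ccc(O)cc1O | target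

**Step count and risks**

Total steps: 8. Longest linear sequence: 5 steps (7 → 8 → 10 → 13 → 14 → 15; the branch 1 → 3 → 5 → 6 → 14 → 15 is equally long).

Steps most likely to fail:

1. Step 7 (key coupling). The transfer of the ortho-benzyloxy aryl group from copper(III) to the hindered C-3 may be slow. Protodesilylation of 6 and silyl-triflate-promoted Mukaiyama–Michael addition of 6 to the enone of 13 could then take over. The fallback runs the coupling before the enone exists; it sets out from 8 (with 6 and 9) and rejoins the route at 14. Aldehyde 8 is oxidised and coupled with 1,3,5-trimethoxybenzene as in step 6 to give [2-(benzyloxy)-5-formylphenyl](2,4,6-trimethoxyphenyl)iodonium trifluoromethanesulfonate F1. Copper-catalysed arylation of 6 with this salt, as in step 7, should give 4-(benzyloxy)-3-[(2R,3S)-5,7-bis(benzyloxy)-2-[4-(benzyloxy)phenyl]-4-oxo-3,4-dihydro-2H-chromen-3-yl]benzaldehyde F2. Ketone 9 is α-brominated (CuBr2, EtOAc/CHCl3, reflux) to 2-bromo-1-[2,4-bis(benzyloxy)phenyl]ethan-1-one F3, which with PPh3 and then aqueous Na2CO3 gives the stabilised ylide 1-[2,4-bis(benzyloxy)phenyl]-2-(triphenyl-λ5-phosphanylidene)ethan-1-one F4. A Wittig reaction of the aldehyde with this ylide in toluene at 90 °C is neutral, should not touch C-2 or C-3, and should give the E enone 14.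

2. Step 6 (iodonium salt). The peracid may over-oxidise the enone or the electron-rich aryl ketone (epoxidation, Baeyer–Villiger reaction). The λ3-iodane may also arylate the 2,4-bis(benzyloxy)phenyl ring of a second molecule before trimethoxybenzene is added, and the sulfonic acid may cleave a benzyl ether. The fallback gives up iodine(III); it sets out from 10 (with 6) and rejoins the route at 14. Iodide 10 is coupled directly with the tin enolate generated in situ from 6 (Bu3SnF, Pd2(dba)3, P(t-Bu)3, toluene, 80 °C), a palladium(0) cross-coupling of silyl enol ethers with aryl halides; no new compound is made (F0).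

3. Step 2 (asymmetric 1,4-addition). Carbometalation of the electron-rich 5,7-dialkoxychromone may be slow, and ring opening of the rhodium enolate to the 2'-hydroxychalcone could erode yield and enantiomeric purity. The fallback is a classical flavanone assembly with kinetic resolution; it sets out from 1 and rejoins the route at 5. Claisen–Schmidt condensation of 1 with 4-(benzyloxy)benzaldehyde (KOH, EtOH) should give (2E)-1-[2,4-bis(benzyloxy)-6-hydroxyphenyl]-3-[4-(benzyloxy)phenyl]prop-2-en-1-one F5. Oxa-Michael ring closure (NaOAc, EtOH, reflux) gives racemic 5,7-bis(benzyloxy)-2-[4-(benzyloxy)phenyl]-2,3-dihydro-4H-chromen-4-one F6. Asymmetric transfer hydrogenation (Rh(III)–TsDPEN catalyst, HCO2H/Et3N, stopped near half conversion, catalyst antipode chosen so that the 2S ketone is reduced faster) should convert the unwanted enantiomer into (2S,4S)-5,7-bis(benzyloxy)-2-[4-(benzyloxy)phenyl]-3,4-dihydro-2H-chromen-4-ol F7 and leave the 2R ketone 5, which is separated by chromatography.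

**Further compounds**

F1 | step 7 | [2-(benzyloxy)-5-formylphenyl](2,4,6-trimethoxyphenyl)iodonium trifluoromethanesulfonate | COc1cc(OC)c([I+]c2cc(C=O)ccc2OCc2ccccc2)c(OC)c1.[O-]S(=O)(=O)C(F)(F)F
F2 | step 7 | 4-(benzyloxy)-3-[(2R,3S)-5,7-bis(benzyloxy)-2-[4-(benzyloxy)phenyl]-4-oxo-3,4-dihydro-2H-chromen-3-yl]benzaldehyde | O=Cc1ccc(OCc2ccccc2)c([C@@H]3C(=O)c4c(OCc5ccccc5)cc(OCc5ccccc5)cc4O[C@H]3c3ccc(OCc4ccccc4)cc3)c1
F3 | step 7 | 2-bromo-1-[2,4-bis(benzyloxy)phenyl]ethan-1-one | O=C(CBr)c1ccc(OCc2ccccc2)cc1OCc1ccccc1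
F4 | step 7 | 1-[2,4-bis(benzyloxy)phenyl]-2-(triphenyl-λ5-phosphanylidene)ethan-1-one | O=C(C=P(c1ccccc1)(c1ccccc1)c1ccccc1)c1ccc(OCc2ccccc2)cc1OCc1ccccc1
F0 | step 6 | none | none
F5 | step 2 | (2E)-1-[2,4-bis(benzyloxy)-6-hydroxyphenyl]-3-[4-(benzyloxy)phenyl]prop-2-en-1-one | O=C(/C=C/c1ccc(OCc2ccccc2)cc1)c1c(O)cc(OCc2ccccc2)cc1OCc1ccccc1
F6 | step 2 | rac-5,7-bis(benzyloxy)-2-[4-(benzyloxy)phenyl]-2,3-dihydro-4H-chromen-4-one | O=C1CC(c2ccc(OCc3ccccc3)cc2)Oc2cc(OCc3ccccc3)cc(OCc3ccccc3)c12
F7 | step 2 | (2S,4S)-5,7-bis(benzyloxy)-2-[4-(benzyloxy)phenyl]-3,4-dihydro-2H-chromen-4-ol | O[C@H]1C[C@@H](c2ccc(OCc3ccccc3)cc2)Oc2cc(OCc3ccccc3)cc(OCc3ccccc3)c12
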